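| flask | substrate | reagent | remark | time |
|---|---|---|---|---|
| delta | 12 mM | 125 mM | run made earlier |  |
| zeta | 19 mM | 125 mM | run made earlier |  |
| gamma | 25 mM | 190 mM | run made earlier |  |
| flask | 25 mM | 125 mM |  | 8.0 d |

- delta (time / d: tautomer / %, target / %): 0.104: 16.0, 19.1; 0.417: 6.9, 65.7; 2.08: 0.3, 100.1; 10.0: 0, 100.3
- zeta (time / d: tautomer / %, target / %): 0.104: 17.2, 18.0; 0.417: 7.6, 66.5; 2.08: 0, 100.4; 10.0: 0, 99.3
- gamma (time / d: tautomer / %, target / %): 0.104: 10.9, 21.7; 0.417: 4.7, 69.0; 2.08: 0, 100.4; 10.0: 0.5, 100.4

(each reading ± 0.5 percentage points)

- a reading or a percentage of target counts all its forms, free or not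

1. the moment within 8.0 d at which there is most tautomer
2. the amount of tautomer, in percent of the substrate charged, at that time

The flask holds 25 mM of substrate against 125 mM of reagent, so with reagent in excess I treat the loss of tautomer to target as pseudo-first-order. In the first instants the delta run, at the same reagent charge, already reads 16.0% tautomer and 19.1% target.

In the middle, from 0.104 d to 0.417 d, I replace the falling tautomer curve of the delta run by its mean. Target gained, divided by that mean and by the interval, gives 13.0 /d: this is the trapping frequency f, the share of standing tautomer turned into target per day. The zeta run, with another substrate charge at the same reagent, gives 12.5 /d. The gamma run, with both charges changed from delta, gives 19.4 /d, a ratio of 1.49 to delta for a reagent ratio of 1.52, so I let f follow reagent and give the flask the delta value, a half-life of 0.0533 d.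

At the peak, making equals trapping. Assuming equal making, tautomer scales inversely with f, so the first gamma reading, taken at the substrate charge of the flask but with more reagent, scales to my estimate of 16.6%. Target divided by f and by the time puts the delta mean from the start to the first reading at 14.1%, against 16.0% read at the end of that interval, so I take the curve to rise early and place the peak of the flask just before 0.104 d. Later the delta run stands lower: at 2.08 d it reads 0.3% tautomer.

The forecast says 18% at 0.088 d, higher than my estimate, on the view of “reversible tautomerisation followed by trapping of the tautomer by reagent”.

The flask gives 16.7% at 0.0931 d.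

    substrate ⇌ tautomer (K = 1.10, k = 6.90 × 10⁻⁵ /s)
    substrate + reagent ⇌ isomer of the product (K = 2.60 /M, k = 4.70 × 10⁻⁴ /M/s)
    reagent + tautomer → target (k = 0.00130 /M/s)
    crystals ⇌ target, rate k4*(cs4 - [target]) while solid is left; crystals form when [target] > cs4 (solubility = 22.0 mM, k = 0.00230 /s)

For the neighbour flask, charged with 75 mM of reagent, I scale f to 7.80 /d, a half-life of 0.0889 d. Carrying over the flask's making at its peak, 16.7% at f, gives 27.9% for this neighbour. Its simulated peak is lower, at 22.8%.

(The numbers in the tables were generated by integration with made-up constants; scatter was added.)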